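**Retrosynthetic overview**

1. Feature: ring A (C1–C5 and C10, halimane numbering; ring B = C5–C10) is a cyclohexene whose C1=C10 alkene and quaternary C4 (Me, CO2Me), bonded to ring-fusion C5, map onto a ring-B diene C2=C1–C10=C5 plus a C3=C4 methacrylate.
2. 22 ⇒ 21 by Sharpless epoxidation (C13, C14); 21 ⇒ 17 by building C13–C15 and the (E)-alkene from the C13 alcohol (oxidation, alkynylation, carboalumination–hydroxymethylation).
3. 17 ⇒ 13: the C1 silyl enol ether left by the cycloaddition becomes the C1 enol triflate and then C1–H, so the alkene stays at C1=C10. The allyl group is hydroborated before the palladium reduction, because a C1 vinylpalladium next to an intact allyl group could cyclise onto it.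
4. 13 ⇒ 11 + 12 by Diels–Alder disconnection of C2–C3 and C4–C5; 11 ⇒ 5 by enol triflation, Stille acetylation and silylation; 5 ⇒ 1 + 2 by asymmetric conjugate methylation–allylation (C8, C9).
5. Ring order: ring B comes from 1; ring A is closed in step 5.

Key step: step 5

The enantiomer of the ligand in step 1 is chosen to deliver methyl to the enone face that gives (3R) in 5.

**Route**

Step 1
Reactants: 1 2-methylcyclohex-2-en-1-one; 2 allyl bromide
Product: 5 (2S,3R)-2-allyl-2,3-dimethylcyclohexan-1-one, via dimethylaluminium enolate 3 (not isolated), via lithium aluminate enolate 4 (not isolated)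
Conditions: Me3Al, Cu(OTf)2 (2 mol%), phosphoramidite from BINOL and bis(1-phenylethyl)amine (4 mol%; all-like diastereomer, whichever enantiomer leads to the 3R series), Et2O, −30 °C; then MeLi, HMPA, THF, −30 °C; then 2, −30 → 0 °C
Reagents that add atoms: trimethylaluminium C[Al](C)C; allyl bromide C=CCBr
Why: Copper-catalysed asymmetric conjugate addition sets C8 (R) under ligand control, and the MeLi-activated enolate is C-allylated at its tetrasubstituted carbon anti to the new C8 methyl, which sets C9 (S) with the two methyls cis (tandem conjugate addition–enolate alkylation).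

Step 2
Reactants: 5 (2S,3R)-2-allyl-2,3-dimethylcyclohexan-1-one
Product: 7 (5R,6S)-6-allyl-5,6-dimethylcyclohex-1-en-1-yl trifluoromethanesulfonate, via lithium enolate 6 (not isolated)
Conditions: LiN(iPr)2, THF, −78 °C; then PhNTf2, −78 °C → rt
Reagents that add atoms: N-phenylbis(trifluoromethanesulfonimide) O=S(=O)(N(c1ccccc1)S(=O)(=O)C(F)(F)F)C(F)(F)F
Why: Only the C5 methylene can be deprotonated because C9 is quaternary, and the lithium enolate is O-sulfonylated by PhNTf2 (enol triflate formation) without touching a stereocentre.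

Step 3
Reactants: 7 (5R,6S)-6-allyl-5,6-dimethylcyclohex-1-en-1-yl trifluoromethanesulfonate; 8 tributyl(1-ethoxyvinyl)stannane
Product: 10 1-[(5R,6S)-6-allyl-5,6-dimethylcyclohex-1-en-1-yl]ethan-1-one, via ethoxydiene 9 (not isolated)
Conditions: Pd(PPh3)4 (5 mol%), LiCl (3 equiv), THF, reflux; then 1 M HCl, rt
Reagents that add atoms: tributyl(1-ethoxyvinyl)stannane CCCC[Sn](CCCC)(CCCC)C(=C)OCC; water O
Why: Stille coupling of the enol triflate with the acyl-anion-equivalent stannane (LiCl-assisted transmetalation) and acid hydrolysis of the enol ether should give the methyl enone, the allyl group being placed so that only disfavoured 4-exo or 5-endo Heck closures could compete.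

Step 4
Reactants: 10 1-[(5R,6S)-6-allyl-5,6-dimethylcyclohex-1-en-1-yl]ethan-1-one
Product: 11 tert-butyl({1-[(5R,6S)-6-allyl-5,6-dimethylcyclohex-1-en-1-yl]ethenyl}oxy)dimethylsilane
Conditions: TBSOTf, Et3N, CH2Cl2, −78 → 0 °C
Reagents that add atoms: tert-butyldimethylsilyl trifluoromethanesulfonate CC(C)(C)[Si](C)(C)OS(=O)(=O)C(F)(F)F
Why: Soft enolisation (silyl triflate/amine) removes a proton from the acetyl methyl group, the kinetic site, and gives the cross-conjugated 2-silyloxydiene C2=C1(OTBS)–C10=C5.

Step 5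
Reactants: 11 tert-butyl({1-[(5R,6S)-6-allyl-5,6-dimethylcyclohex-1-en-1-yl]ethenyl}oxy)dimethylsilane; 12 methyl methacrylate
Product: 13 methyl (1S,5S,6R,8aR)-5-allyl-4-[(tert-butyldimethylsilyl)oxy]-1,5,6-trimethyl-1,2,3,5,6,7,8,8a-octahydronaphthalene-1-carboxylate
Conditions: 12 (5 equiv), MeAlCl2 (0.3 equiv), 2,6-di-tert-butyl-4-methylpyridine (0.1 equiv), CH2Cl2, −78 → −20 °C
Reagents that add atoms: methyl methacrylate C=C(C)C(=O)OC
Why: The Lewis-acid-bound methacrylate and the s-cis diene C2=C1(OTBS)–C10=C5 should combine in a concerted, asynchronous [4+2] cycloaddition, suprafacial on both partners, with C2–C3 bonding ahead of C4–C5; the closest known reaction type is the Diels–Alder reaction of 2-silyloxy-1,3-dienes with acrylates. Ring A closes as a six-membered carbocycle by this cycloaddition, fused to ring B at C5–C10, and its alkene is born as the C1(OTBS)=C10 silyl enol ether. The regiochemistry follows from the largest diene HOMO coefficient at C2 (the enol ether terminus) meeting the methacrylate β-carbon C3, which places quaternary C4 para to C1 and next to C5. C4 (S) is set by the ester-endo transition state, in which the complexed ester lies under C1/C10 and ends trans to H5, an arrangement favoured by secondary overlap that the Lewis acid strengthens. C5 (R) is set by attack on the diene face anti to the C9 methyl: in the half-chair with the C8 methyl equatorial, the cis C9 methyl is pseudoaxial and blocks its own face while the allyl group is pseudoequatorial, and the alternative half-chair has an axial group on both faces. The step therefore needs facial and endo selectivity, and both rest on the cis C8/C9 dimethyl array and on Lewis-acid complexation of the ester.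

Step 6
Reactants: 13 methyl (1S,5S,6R,8aR)-5-allyl-4-[(tert-butyldimethylsilyl)oxy]-1,5,6-trimethyl-1,2,3,5,6,7,8,8a-octahydronaphthalene-1-carboxylate
Product: 14 methyl (1S,5S,6R,8aR)-5-allyl-1,5,6-trimethyl-4-(trifluoromethanesulfonyloxy)-1,2,3,5,6,7,8,8a-octahydronaphthalene-1-carboxylate
Conditions: CsF (dried), PhNTf2, DME, rt
Reagents that add atoms: N-phenylbis(trifluoromethanesulfonimide) O=S(=O)(N(c1ccccc1)S(=O)(=O)C(F)(F)F)C(F)(F)F
Why: Fluoride cleaves the Si–O bond and the enolate, released regiospecifically as C1(O)=C10, is trapped at once by PhNTf2 (direct silyl enol ether to vinyl triflate conversion), so the double bond cannot migrate and no oxidant or free hydroxyl meets the enol ether.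

Step 7
Reactants: 14 methyl (1S,5S,6R,8aR)-5-allyl-1,5,6-trimethyl-4-(trifluoromethanesulfonyloxy)-1,2,3,5,6,7,8,8a-octahydronaphthalene-1-carboxylate
Product: 16 methyl (1S,5S,6R,8aR)-5-(3-hydroxypropyl)-1,5,6-trimethyl-4-(trifluoromethanesulfonyloxy)-1,2,3,5,6,7,8,8a-octahydronaphthalene-1-carboxylate, via B-alkyl-9-borabicyclononane 15 (not isolated)
Conditions: 9-BBN, THF, 0 °C → rt; then NaBO3·4H2O, H2O, rt
Reagents that add atoms: sodium perborate [Na+].[Na+].O[B-]1(O)OO[B-](O)(O)OO1
Why: 9-BBN hydroborates only the monosubstituted terminal alkene (anti-Markovnikov) while the tetrasubstituted vinyl triflate and the ester are inert, and mild perborate oxidation gives the C13 alcohol and removes the side-chain alkene before any palladium chemistry at C1.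

Step 8
Reactants: 16 methyl (1S,5S,6R,8aR)-5-(3-hydroxypropyl)-1,5,6-trimethyl-4-(trifluoromethanesulfonyloxy)-1,2,3,5,6,7,8,8a-octahydronaphthalene-1-carboxylate
Product: 17 methyl (1S,5S,6R,8aR)-5-(3-hydroxypropyl)-1,5,6-trimethyl-1,2,3,5,6,7,8,8a-octahydronaphthalene-1-carboxylate
Conditions: Pd(OAc)2 (5 mol%), PPh3 (10 mol%), Bu3N, HCO2H, DMF, 60 °C
Reagents that add atoms: none
Why: Palladium-catalysed formate reduction of the vinyl triflate (oxidative addition, decarboxylation of the palladium formate, C–H reductive elimination) replaces OTf by H with the alkene fixed at C1=C10, and with a saturated side chain the vinylpalladium has no alkene to insert.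

Step 9
Reactants: 17 methyl (1S,5S,6R,8aR)-5-(3-hydroxypropyl)-1,5,6-trimethyl-1,2,3,5,6,7,8,8a-octahydronaphthalene-1-carboxylate
Product: 18 methyl (1S,5S,6R,8aR)-1,5,6-trimethyl-5-(3-oxopropyl)-1,2,3,5,6,7,8,8a-octahydronaphthalene-1-carboxylate
Conditions: Dess–Martin periodinane, CH2Cl2, 0 °C → rt
Reagents that add atoms: none
Why: Dess–Martin oxidation should take the primary alcohol to the aldehyde without affecting the trisubstituted alkene or the ester.

Step 10
Reactants: 18 methyl (1S,5S,6R,8aR)-1,5,6-trimethyl-5-(3-oxopropyl)-1,2,3,5,6,7,8,8a-octahydronaphthalene-1-carboxylate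
Product: 19 methyl (1S,5S,6R,8aR)-5-(but-3-yn-1-yl)-1,5,6-trimethyl-1,2,3,5,6,7,8,8a-octahydronaphthalene-1-carboxylate
Conditions: dimethyl (1-diazo-2-oxopropyl)phosphonate, K2CO3, MeOH, 0 °C → rt
Reagents that add atoms: dimethyl (1-diazo-2-oxopropyl)phosphonate COP(=O)(OC)C(=[N+]=[N-])C(C)=O
Why: Ohira–Bestmann (Seyferth–Gilbert) homologation converts the aldehyde into the terminal alkyne C13≡C14 under mild carbonate/methanol conditions, in which the aldehyde has no epimerisable α-centre and methanolysis of the methyl ester is degenerate.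

Step 11
Reactants: 19 methyl (1S,5S,6R,8aR)-5-(but-3-yn-1-yl)-1,5,6-trimethyl-1,2,3,5,6,7,8,8a-octahydronaphthalene-1-carboxylate
Product: 21 methyl (1S,5S,6R,8aR)-5-[(3E)-5-hydroxy-3-methylpent-3-en-1-yl]-1,5,6-trimethyl-1,2,3,5,6,7,8,8a-octahydronaphthalene-1-carboxylate, via alkenyldimethylalane 20 (not isolated)
Conditions: Me3Al (2.5 equiv), Cp2ZrCl2 (0.25 equiv), CH2Cl2, 0 °C → rt; then (CH2O)n, 0 °C → rt; aq. Rochelle salt
Reagents that add atoms: trimethylaluminium C[Al](C)C; paraformaldehyde (as formaldehyde) C=O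
Why: Negishi zirconium-catalysed carboalumination adds methyl and aluminium syn across the alkyne with methyl on the internal carbon C13, and the alkenylalane is hydroxymethylated by formaldehyde with retention, so the (13E)-allylic alcohol should result while the hindered neopentyl-type C4 ester resists Me3Al.

Step 12
Reactants: 21 methyl (1S,5S,6R,8aR)-5-[(3E)-5-hydroxy-3-methylpent-3-en-1-yl]-1,5,6-trimethyl-1,2,3,5,6,7,8,8a-octahydronaphthalene-1-carboxylate
Product: 22 methyl (1S,5S,6R,8aR)-5-{2-[(2S,3S)-3-(hydroxymethyl)-2-methyloxiran-2-yl]ethyl}-1,5,6-trimethyl-1,2,3,5,6,7,8,8a-octahydronaphthalene-1-carboxylate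
Conditions: Ti(OiPr)4 (10 mol%), L-(+)-diethyl tartrate (12 mol%), t-BuOOH (2 equiv), 4 Å MS, CH2Cl2, −20 °C
Reagents that add atoms: tert-butyl hydroperoxide CC(C)(C)OO
Why: Sharpless asymmetric epoxidation is directed by the allylic hydroxyl, so the isolated C1=C10 alkene is untouched, and the L-(+)-tartrate catalyst should deliver oxygen to the face of the (E)-3-methyl-2-alkenol that gives (13S,14S), as it does for geraniol-type substrates (reagent control).

**Compound list**

1 | 2-methylcyclohex-2-en-1-one | CC1=CCCCC1=O | starting material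
2 | allyl bromide | C=CCBr | starting material
3 | dimethylaluminium (3R)-2,3-dimethylcyclohex-1-en-1-olate | C[C@@H]1CCCC(O[Al](C)C)=C1C | intermediate
4 | lithium trimethyl[(3R)-2,3-dimethylcyclohex-1-en-1-olato]aluminate | C[C@@H]1CCCC(O[Al-](C)(C)C)=C1C.[Li+] | intermediate
5 | (2S,3R)-2-allyl-2,3-dimethylcyclohexan-1-one | O=C1CCC[C@@H](C)[C@]1(C)CC=C | intermediate
6 | lithium (5R,6S)-6-allyl-5,6-dimethylcyclohex-1-en-1-olate | [Li]OC1=CCC[C@@H](C)[C@]1(C)CC=C | intermediate
7 | (5R,6S)-6-allyl-5,6-dimethylcyclohex-1-en-1-yl trifluoromethanesulfonate | O=S(=O)(OC1=CCC[C@@H](C)[C@]1(C)CC=C)C(F)(F)F | intermediate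
8 | tributyl(1-ethoxyvinyl)stannane | CCCC[Sn](CCCC)(CCCC)C(=C)OCC | starting material
9 | (5R,6S)-6-allyl-1-(1-ethoxyethenyl)-5,6-dimethylcyclohex-1-ene | C=C(OCC)C1=CCC[C@@H](C)[C@]1(C)CC=C | intermediate
10 | 1-[(5R,6S)-6-allyl-5,6-dimethylcyclohex-1-en-1-yl]ethan-1-one | CC(=O)C1=CCC[C@@H](C)[C@]1(C)CC=C | intermediate
11 | tert-butyl({1-[(5R,6S)-6-allyl-5,6-dimethylcyclohex-1-en-1-yl]ethenyl}oxy)dimethylsilane (ring-B 2-silyloxydiene) | C=C(O[Si](C)(C)C(C)(C)C)C1=CCC[C@@H](C)[C@]1(C)CC=C | intermediate
12 | methyl methacrylate | C=C(C)C(=O)OC | starting material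
13 | methyl (1S,5S,6R,8aR)-5-allyl-4-[(tert-butyldimethylsilyl)oxy]-1,5,6-trimethyl-1,2,3,5,6,7,8,8a-octahydronaphthalene-1-carboxylate (halimane: C1 OTBS, 4S,5R,8R,9S) | COC(=O)[C@@]1(C)CCC(O[Si](C)(C)C(C)(C)C)=C2[C@H]1CC[C@@H](C)[C@]2(C)CC=C | intermediate
14 | methyl (1S,5S,6R,8aR)-5-allyl-1,5,6-trimethyl-4-(trifluoromethanesulfonyloxy)-1,2,3,5,6,7,8,8a-octahydronaphthalene-1-carboxylate | COC(=O)[C@@]1(C)CCC(OS(=O)(=O)C(F)(F)F)=C2[C@H]1CC[C@@H](C)[C@]2(C)CC=C | intermediate
15 | B-alkyl-9-borabicyclo[3.3.1]nonane from hydroboration of the allyl group of 14 (boron on C13) | COC(=O)[C@@]1(C)CCC(OS(=O)(=O)C(F)(F)F)=C2[C@H]1CC[C@@H](C)[C@]2(C)CCCB1C2CCCC1CCC2 | intermediate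
16 | methyl (1S,5S,6R,8aR)-5-(3-hydroxypropyl)-1,5,6-trimethyl-4-(trifluoromethanesulfonyloxy)-1,2,3,5,6,7,8,8a-octahydronaphthalene-1-carboxylate | COC(=O)[C@@]1(C)CCC(OS(=O)(=O)C(F)(F)F)=C2[C@H]1CC[C@@H](C)[C@]2(C)CCCO | intermediate
17 | methyl (1S,5S,6R,8aR)-5-(3-hydroxypropyl)-1,5,6-trimethyl-1,2,3,5,6,7,8,8a-octahydronaphthalene-1-carboxylate | COC(=O)[C@@]1(C)CCC=C2[C@H]1CC[C@@H](C)[C@]2(C)CCCO | intermediate
18 | methyl (1S,5S,6R,8aR)-1,5,6-trimethyl-5-(3-oxopropyl)-1,2,3,5,6,7,8,8a-octahydronaphthalene-1-carboxylate | COC(=O)[C@@]1(C)CCC=C2[C@H]1CC[C@@H](C)[C@]2(C)CCC=O | intermediate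
19 | methyl (1S,5S,6R,8aR)-5-(but-3-yn-1-yl)-1,5,6-trimethyl-1,2,3,5,6,7,8,8a-octahydronaphthalene-1-carboxylate | COC(=O)[C@@]1(C)CCC=C2[C@H]1CC[C@@H](C)[C@]2(C)CCC#C | intermediate
20 | (E)-alkenyldimethylalane from carboalumination of 19 (methyl on C13, aluminium on C14) | COC(=O)[C@@]1(C)CCC=C2[C@H]1CC[C@@H](C)[C@]2(C)CC/C(C)=C/[Al](C)C | intermediate
21 | methyl (1S,5S,6R,8aR)-5-[(3E)-5-hydroxy-3-methylpent-3-en-1-yl]-1,5,6-trimethyl-1,2,3,5,6,7,8,8a-octahydronaphthalene-1-carboxylate | COC(=O)[C@@]1(C)CCC=C2[C@H]1CC[C@@H](C)[C@]2(C)CC/C(C)=C/CO | intermediate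
22 | methyl (1S,5S,6R,8aR)-5-{2-[(2S,3S)-3-(hydroxymethyl)-2-methyloxiran-2-yl]ethyl}-1,5,6-trimethyl-1,2,3,5,6,7,8,8a-octahydronaphthalene-1-carboxylate (halimane: 4S,5R,8R,9S,13S,14S) | COC(=O)[C@@]1(C)CCC=C2[C@H]1CC[C@@H](C)[C@]2(C)CC[C@]1(C)O[C@H]1CO | target

**Step count and risks**

Total step count: 12. Longest linear sequence: 12 steps (1 → 22).

Steps most likely to fail:

Step 5. The cycloaddition may discriminate poorly between the two diene faces or between ester-endo and ester-exo approach. The Lewis acid may also strip silicon from the diene so that the reaction stops at an open-chain Michael adduct, and the s-cis diene, crowded by C9, may react slowly. Fallback, from 10 back to 14: an anionic double Michael annulation. Enone 10 is deprotonated at the acetyl methyl with LiN(iPr)2 in THF at −78 °C to the cross-conjugated lithium dienolate F1, and 12 is added. Michael addition of C2 to C3 gives an ester enolate that closes onto C5 of the regenerated enone, leaving the bicyclic lithium C1(O)=C10 enolate F2. PhNTf2 added to the same flask traps F2 as vinyl triflate 14, so steps 4 to 6 are replaced by one operation. The compact, lithium-bridged transition state of such Michael–Michael ring closures normally gives the same relative configuration as the endo cycloadduct.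

Step 11. The alkenylalane may be protonated before it captures depolymerising paraformaldehyde, and a slow run exposes the C4 ester to Me3Al. Fallback, from 19 back to 21: the same carboalumination is run, but alkenylalane 20 is quenched with I2 at −30 °C to give the isolable (E)-vinyl iodide F3. Stille coupling of F3 with (tributylstannyl)methanol (Pd(PPh3)4, toluene, 80 °C) then installs C15 with retention of the alkene geometry and gives 21.

Step 1. Allylation of the activated aluminium enolate may be incomplete, may give O- or poly-allylation, or may erode the trans selectivity at C9. Fallback, from 1 back to 5: after the same conjugate addition, aluminium enolate 3 is O-acylated with allyl chloroformate to give allyl (3R)-2,3-dimethylcyclohex-1-en-1-yl carbonate F4, which is isolated. Pd(PPh3)4 (cat.) in THF at rt then triggers decarboxylative Tsuji allylation, which forms the quaternary carbon regiospecifically with the allyl group delivered anti to the C8 methyl, giving 5.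

**Further compounds**

F1 | step 5 | lithium 1-[(5R,6S)-6-allyl-5,6-dimethylcyclohex-1-en-1-yl]ethen-1-olate | [Li]OC(=C)C1=CCC[C@@H](C)[C@]1(C)CC=C
F2 | step 5 | lithium C1(O)=C10 enolate of methyl (1S,5S,6R,8aR)-5-allyl-1,5,6-trimethyl-4-oxodecahydronaphthalene-1-carboxylate | COC(=O)[C@@]1(C)CCC(O[Li])=C2[C@H]1CC[C@@H](C)[C@]2(C)CC=C
F3 | step 11 | methyl (1S,5S,6R,8aR)-5-[(3E)-4-iodo-3-methylbut-3-en-1-yl]-1,5,6-trimethyl-1,2,3,5,6,7,8,8a-octahydronaphthalene-1-carboxylate | COC(=O)[C@@]1(C)CCC=C2[C@H]1CC[C@@H](C)[C@]2(C)CC/C(C)=C/I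
F4 | step 1 | allyl (3R)-2,3-dimethylcyclohex-1-en-1-yl carbonate | C[C@@H]1CCCC(OC(=O)OCC=C)=C1C
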